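A direct plan would take 2,3,4-trimethoxybenzaldehyde A1 through Dakin oxidation and Fries rearrangement to the acetophenone 1-(2-hydroxy-3,4,5-trimethoxyphenyl)ethan-1-one A2. It would then benzylate the phenol, condense the methyl ketone with 3,4,5-trimethoxybenzaldehyde A3 to the benzyl-protected chalcone A4, move ring B from C2 to C3 with thallium trinitrate to the keto dimethyl acetal A5, and end with hydrogenolysis and acid closure of ring C. Its weakest points would be:
(a) the oxidative 1,2-aryl shift that turns A4 into A5, which would use a stoichiometric, highly toxic trivalent thallium salt on the most advanced material, with two electron-rich arenes open to over-oxidation;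
(b) the Dakin/Fries/benzylation run-up from A1 through A2, three operations that would add only an acetyl group and a protecting group that must come off again;
(c) the detour through the sp3 acetal A5 and its racemic stereocentre, made only to be erased in the last closure.

**Plan of the new route.** Ring C is cut at O1–C2 and C2–C3 (C2 is the carbon of an amide acetal), ring A at C4a–C8a and C5–C6, and the chain at C4–C4a. The enabling feature is ring A itself: its four contiguous oxygen-bearing carbons C8a, C8, C7 and C6 are the four carbons of dimethyl squarate, and C5–H/C4a are a vinyl unit. O1 on C8a lies ortho to the C4 ketone, exactly where a ketene oxygen ends up after ring expansion of a 4-alkenylcyclobutenone. Ring B is bought already attached to C3 (as the arylacetic acid), ring A is made last from the four-membered ring, and ring C closes on the newly formed phenol in the same flask. No aryl shift, thallium, protecting group or Dakin/Fries sequence arises, and the substitution pattern of ring A is fixed by connectivity.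

Key step: step 4

Remark: chromone numbering (O1, C2 … C8a) is used for the atoms of the target. Compounds 4, 5 and 8 are racemic at C4 of the cyclobutenone; this centre is erased in step 4 and the target has no stereocentre. Compounds 1, 2 and 6 are taken as commercial.

Step 1
Reactants: 1 (E)-1,2-bis(tributylstannyl)ethene; 2 dimethyl squarate (3,4-dimethoxycyclobut-3-ene-1,2-dione)
Product: 5 2,3,4-trimethoxy-4-[(E)-2-(tributylstannyl)ethenyl]cyclobut-2-en-1-one (racemic), via (E)-2-(tributylstannyl)ethenyllithium 3 (not isolated), via lithium alkoxide adduct 4 (not isolated)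
Conditions: 1, n-BuLi (1.0 equiv), THF, −78 °C, 1 h; cannulate into 2 (1.1 equiv), THF, −78 °C; then MeOTf (1.5 equiv), −78 → 0 °C
Reagents that add atoms: methyl trifluoromethanesulfonate, COS(=O)(=O)C(F)(F)F
Why: tin–lithium exchange on the symmetrical bis-stannane gives the configurationally stable (E)-vinyllithium 3, which adds 1,2 to one of the two equivalent carbonyl groups of the squaric ester (organolithium addition to a cyclobutenedione), and the tertiary lithium alkoxide 4 is O-methylated in the same flask so that the future 6-OMe is in place; the new quaternary centre is racemic and is erased in step 4.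

Step 2
Reactants: 6 (3,4,5-trimethoxyphenyl)acetic acid
Product: 7 (3,4,5-trimethoxyphenyl)acetyl chloride
Conditions: (COCl)2 (1.3 equiv), DMF (cat.), CH2Cl2, 0 °C → rt, 2 h; concentrate, use crude
Reagents that add atoms: oxalyl chloride, ClC(=O)C(=O)Cl
Why: acid chloride formation through the Vilsmeier-type chloroiminium species from DMF and oxalyl chloride, under conditions that leave the aryl methyl ethers untouched.

Step 3
Reactants: 5 2,3,4-trimethoxy-4-[(E)-2-(tributylstannyl)ethenyl]cyclobut-2-en-1-one; 7 (3,4,5-trimethoxyphenyl)acetyl chloride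
Product: 8 2,3,4-trimethoxy-4-[(1E)-3-oxo-4-(3,4,5-trimethoxyphenyl)but-1-en-1-yl]cyclobut-2-en-1-one (racemic)
Conditions: PhCH2PdCl(PPh3)2 (3 mol %), 2,6-di-tert-butylpyridine (0.1 equiv), CHCl3, CO (1 atm), 50 °C, 6 h
Reagents that add atoms: none
Why: Stille acylation (Kosugi–Migita–Stille ketone synthesis), in which zerovalent palladium adds oxidatively to the acyl chloride, the vinyl group is transferred from tin with retention of the E geometry and reductive elimination gives the enone; the CO atmosphere should hold back decarbonylation of the arylacetyl–palladium species, and 50 °C should stay below the ring-opening temperature of the cyclobutenone.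

Step 4
Reactants: 8 2,3,4-trimethoxy-4-[(1E)-3-oxo-4-(3,4,5-trimethoxyphenyl)but-1-en-1-yl]cyclobut-2-en-1-one
Product: 14 6,7,8-trimethoxy-3-(3,4,5-trimethoxyphenyl)-4H-chromen-4-one, via dienylketene 9 (not isolated), via cyclohexadienone 10 (not isolated), via 2-hydroxydeoxybenzoin 11 (not isolated), via enaminone 12 (not isolated), via 2-(dimethylamino)isoflavanone 13 (not isolated)
Conditions: PhMe (0.02 M), 110 °C, 2 h; then Me2NCH(OMe)2 (3 equiv), 110 °C, 3 h; then AcOH, 80 °C, 30 min
Reagents that add atoms: N,N-dimethylformamide dimethyl acetal, COC(OC)N(C)C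
Why: Heating should open the cyclobutenone by conrotatory 4π electrocyclic cleavage of its C1–C4 bond to the dienylketene 9, whose ketene carbon (future C8a) and enone α-carbon (future C4a) close ring A by a disrotatory 6π electrocyclisation; the dienone 10 has its only sp3 C–H between two carbonyl groups and should tautomerise at once to the hydrogen-bonded phenol 11. The closest known reaction type is the Moore rearrangement of 4-alkenyl-4-alkoxycyclobutenones to highly substituted phenols, and the annulation that follows is the standard closure of a 2-hydroxydeoxybenzoin to an isoflavone with an amide acetal. Ring A thus closes in a 6π electrocyclic mode, and ring C closes in the same flask when the acetal condenses with the only active methylene (C3, between the ketone and ring B) to the enaminone 12, whose β-carbon (C2) is attacked 6-endo by the phenol oxygen, dimethylamine leaving from the aminal 13. No stereocentre survives, since the quaternary centre of 8 and the transient sp3 carbons of 10 and 13 all end as sp2 atoms of the target. The step needs torquoselective ring opening with the alkenyl group turning inward, which the C4 methoxy group should secure because the donor oxygen rotates outward, and it needs a single substitution pattern on ring A, which is fixed by connectivity because C8a, C8, C7 and C6 arrive as an intact chain from the squarate and C5/C4a from the vinyl unit. The acetal is added only after the ring expansion so that methanol and dimethylamine never meet the electrophilic vinylogous ester of the cyclobutenone.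

**Compound list**

1 | (E)-1,2-bis(tributylstannyl)ethene | CCCC[Sn](CCCC)(CCCC)/C=C/[Sn](CCCC)(CCCC)CCCC | starting material
2 | dimethyl squarate (3,4-dimethoxycyclobut-3-ene-1,2-dione) | COC1=C(OC)C(=O)C1=O | starting material
3 | (E)-2-(tributylstannyl)ethenyllithium | [Li]/C=C/[Sn](CCCC)(CCCC)CCCC | intermediate (not isolated)
4 | lithium 2,3-dimethoxy-4-oxo-1-[(E)-2-(tributylstannyl)ethenyl]cyclobut-2-en-1-olate (racemic) | [Li]OC1(/C=C/[Sn](CCCC)(CCCC)CCCC)C(OC)=C(OC)C1=O | intermediate (not isolated)
5 | 2,3,4-trimethoxy-4-[(E)-2-(tributylstannyl)ethenyl]cyclobut-2-en-1-one (racemic) | COC1(/C=C/[Sn](CCCC)(CCCC)CCCC)C(OC)=C(OC)C1=O | intermediate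
6 | (3,4,5-trimethoxyphenyl)acetic acid | COc1cc(CC(=O)O)cc(OC)c1OC | starting material
7 | (3,4,5-trimethoxyphenyl)acetyl chloride | COc1cc(CC(=O)Cl)cc(OC)c1OC | intermediate
8 | 2,3,4-trimethoxy-4-[(1E)-3-oxo-4-(3,4,5-trimethoxyphenyl)but-1-en-1-yl]cyclobut-2-en-1-one (racemic) | COC1(/C=C/C(=O)Cc2cc(OC)c(OC)c(OC)c2)C(OC)=C(OC)C1=O | intermediate
9 | (3Z,5E)-2,3,4-trimethoxy-8-(3,4,5-trimethoxyphenyl)octa-1,3,5-triene-1,7-dione | O=C=C(OC)/C(OC)=C(OC)\C=C\C(=O)Cc1cc(OC)c(OC)c(OC)c1 | intermediate (not isolated)
10 | 2,3,4-trimethoxy-6-[(3,4,5-trimethoxyphenyl)acetyl]cyclohexa-2,4-dien-1-one (racemic) | COC1=CC(C(=O)Cc2cc(OC)c(OC)c(OC)c2)C(=O)C(OC)=C1OC | intermediate (not isolated)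
11 | 1-(2-hydroxy-3,4,5-trimethoxyphenyl)-2-(3,4,5-trimethoxyphenyl)ethan-1-one | COc1cc(CC(=O)c2cc(OC)c(OC)c(OC)c2O)cc(OC)c1OC | intermediate (not isolated)
12 | 3-(dimethylamino)-1-(2-hydroxy-3,4,5-trimethoxyphenyl)-2-(3,4,5-trimethoxyphenyl)prop-2-en-1-one (C=C geometry not defined, both isomers close) | CN(C)C=C(C(=O)c1cc(OC)c(OC)c(OC)c1O)c1cc(OC)c(OC)c(OC)c1 | intermediate (not isolated)
13 | 2-(dimethylamino)-6,7,8-trimethoxy-3-(3,4,5-trimethoxyphenyl)-2,3-dihydro-4H-chromen-4-one (racemic diastereomer mixture) | CN(C)C1Oc2c(OC)c(OC)c(OC)cc2C(=O)C1c1cc(OC)c(OC)c(OC)c1 | intermediate (not isolated)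
14 | 6,7,8-trimethoxy-3-(3,4,5-trimethoxyphenyl)-4H-chromen-4-one | COc1cc(-c2coc3c(OC)c(OC)c(OC)cc3c2=O)cc(OC)c1OC | target

**Step count and risks**

Total step count: 4. Longest linear sequence: 3 (steps 1, 3, 4).

Steps most likely to fail:

Step 3. The acylation may suffer from decarbonylation of the arylacetyl–palladium species, from acid-induced loss of the C4 methoxy group of the cyclobutenone, or from premature thermal ring opening during the coupling. The fallback sets out from 5 and works at or below room temperature without an acid chloride. Iododestannylation (I2, CH2Cl2, 0 °C) should give 4-[(E)-2-iodoethenyl]-2,3,4-trimethoxycyclobut-2-en-1-one F1. A Nozaki–Hiyama–Kishi addition (CrCl2, NiCl2 (cat.), DMF, rt) to commercial (3,4,5-trimethoxyphenyl)acetaldehyde F2 should give the allylic alcohol 4-[(1E)-3-hydroxy-4-(3,4,5-trimethoxyphenyl)but-1-en-1-yl]-2,3,4-trimethoxycyclobut-2-en-1-one F3. Oxidation with Dess–Martin periodinane (NaHCO3, CH2Cl2, 0 °C) comes back to the route at 8.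

Step 4. The dienylketene may be diverted before it closes onto the electron-poor alkene terminus (dimerisation, capture by adventitious nucleophiles), or the amide acetal may O-methylate the phenol instead of condensing. The fallback sets out from 2 and separates ring expansion from acylation. Addition of vinylmagnesium bromide (THF, −78 °C) and trapping with MeOTf should give 4-ethenyl-2,3,4-trimethoxycyclobut-2-en-1-one F4. Its thermolysis (PhMe, 110 °C), the parent case of the ring expansion, should give 2,3,4-trimethoxyphenol F5. Acylation with 7 (pyridine, CH2Cl2) should give 2,3,4-trimethoxyphenyl (3,4,5-trimethoxyphenyl)acetate F6. A Fries rearrangement promoted by BF3·OEt2 (90 °C, then water) to the only free ortho position comes back to the route at 11, which is then isolated and taken through the second half of step 4 to 14.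

Step 1. Incomplete or twofold tin–lithium exchange, twofold addition to the squarate, or sluggish O-methylation of the hindered tertiary alkoxide may give mixtures. The fallback sets out from 2 and brings in the two carbons as an alkyne, with tin added afterwards. Lithium (trimethylsilyl)acetylide (THF, −78 °C, NH4Cl quench) should give 4-hydroxy-2,3-dimethoxy-4-[(trimethylsilyl)ethynyl]cyclobut-2-en-1-one F7. Methylation (MeI, Ag2O, K2CO3, MeCN, rt) should give 2,3,4-trimethoxy-4-[(trimethylsilyl)ethynyl]cyclobut-2-en-1-one F8. Buffered desilylation (tetrabutylammonium fluoride, AcOH, THF, 0 °C) should give 4-ethynyl-2,3,4-trimethoxycyclobut-2-en-1-one F9. Syn hydrostannylation (Bu3SnH, PdCl2(PPh3)2 (2 mol %), THF, 0 °C) should place tin on the terminal carbon, away from the quaternary centre, and comes back to the route at 5.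

Further compounds
F1 | step 3 | 4-[(E)-2-iodoethenyl]-2,3,4-trimethoxycyclobut-2-en-1-one (racemic) | COC1(/C=C/I)C(OC)=C(OC)C1=O
F2 | step 3 | (3,4,5-trimethoxyphenyl)acetaldehyde | COc1cc(CC=O)cc(OC)c1OC
F3 | step 3 | 4-[(1E)-3-hydroxy-4-(3,4,5-trimethoxyphenyl)but-1-en-1-yl]-2,3,4-trimethoxycyclobut-2-en-1-one (diastereomer mixture) | COC1(/C=C/C(O)Cc2cc(OC)c(OC)c(OC)c2)C(OC)=C(OC)C1=O
F4 | step 4 | 4-ethenyl-2,3,4-trimethoxycyclobut-2-en-1-one (racemic) | COC1(C=C)C(OC)=C(OC)C1=O
F5 | step 4 | 2,3,4-trimethoxyphenol | COc1ccc(O)c(OC)c1OC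
F6 | step 4 | 2,3,4-trimethoxyphenyl (3,4,5-trimethoxyphenyl)acetate | COc1cc(CC(=O)Oc2ccc(OC)c(OC)c2OC)cc(OC)c1OC
F7 | step 1 | 4-hydroxy-2,3-dimethoxy-4-[(trimethylsilyl)ethynyl]cyclobut-2-en-1-one (racemic) | COC1=C(OC)C(O)(C#C[Si](C)(C)C)C1=O
F8 | step 1 | 2,3,4-trimethoxy-4-[(trimethylsilyl)ethynyl]cyclobut-2-en-1-one (racemic) | COC1=C(OC)C(OC)(C#C[Si](C)(C)C)C1=O
F9 | step 1 | 4-ethynyl-2,3,4-trimethoxycyclobut-2-en-1-one (racemic) | COC1=C(OC)C(OC)(C#C)C1=O
A1 | direct plan | 2,3,4-trimethoxybenzaldehyde | COc1ccc(C=O)c(OC)c1OC
A2 | direct plan | 1-(2-hydroxy-3,4,5-trimethoxyphenyl)ethan-1-one | CC(=O)c1cc(OC)c(OC)c(OC)c1O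
A3 | direct plan | 3,4,5-trimethoxybenzaldehyde | COc1cc(C=O)cc(OC)c1OC
A4 | direct plan | (2E)-1-[2-(benzyloxy)-3,4,5-trimethoxyphenyl]-3-(3,4,5-trimethoxyphenyl)prop-2-en-1-one | COc1cc(/C=C/C(=O)c2cc(OC)c(OC)c(OC)c2OCc2ccccc2)cc(OC)c1OC
A5 | direct plan | 1-[2-(benzyloxy)-3,4,5-trimethoxyphenyl]-3,3-dimethoxy-2-(3,4,5-trimethoxyphenyl)propan-1-one (racemic) | COC(OC)C(c1cc(OC)c(OC)c(OC)c1)C(=O)c1cc(OC)c(OC)c(OC)c1OCc1ccccc1
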